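Late in the run, I expect this flask to hold a closed account of J, so I keep that account by hand.

X 10 mM; J 2.20 equiv (in portions, 2); G 10 mM; time 15 d; the portions of J follow each other after 15 h, the first at the start

    J + X → J.X (k1 = 13.0 M⁻¹ h⁻¹)
    J + G → J.G (k2 = 6.07 M⁻¹ h⁻¹)
    X ⇌ Z (K3 = 1.27, k3 = 0.257 h⁻¹)
    G ⇌ Z (K3 = 1.27, k3 = 0.257 h⁻¹)
    2 J → J2 (k5 = 2.16 M⁻¹ h⁻¹)

- J is single-handed; X and G are mirror images of each other, charged as a racemate, each of them at the stated concentration
- for a step with 2 of a species take k times the square, and two of it per event
- the reaction counts as stopped when no species that holds the X and G together changes by six tenths of a point or more over the second half of the time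
- run time (flask): 15 d
- the handed part of J does not stay in what it makes, so the products of the two hands are mirror images too

- the state of affairs at 15 d: stopped, and by what, or still going (it is still moving / J has run out first / all of X has reacted / forward and back rates have come level)
- J.X at 15 d, in percent of the X and G together charged
- J.G at 15 d, in percent of the X and G together charged
- Z at 15 d, in percent of the X and G together charged
- amount of J.X if the flask were left three thousand times as long, in percent of the X and G together charged

The ledger has few entries: one J goes into J.X or J.G, and two J go into one J2. I book X, G and Z as one pool in balance, because the relaxation half-life of G and Z, 0.0629 d, is shorter than the 0.48 d half-life of J by its step with G, reckoned with G held at its charge. The booking is rough: a fresh portion of J takes X at 0.143 h⁻¹ per unit of X, which is less than the 0.257 h⁻¹ of X into Z but of like size. Within the pool, X and G each hold a share of 0.306, and Z holds 0.388.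

The quantity I carry is the leak number, the J lost to J2 for each J captured at a moment when cJ equals the c of the pool: 0.741. At other moments, the loss per capture scales with cJ over the pool's c.

Integrating this balance gives a rule. Take m as one minus the leak number and b as a portion of J over the pool it meets. When that portion is used up, the pool keeps the fraction (one minus m times b) raised to the power one over m. Here m is 0.259.

The first portion has b of 0.550, and the pool keeps 0.552. I book it as finished before the second comes 15 h later, which is a simplification of mine. That portion meets a smaller pool, so its b is 0.996, and 0.175 of the charged pool stays. The books close with 82.5% captured and 17.5% unbound, so I expect J to run out first. Captures split as the two constants do, which gives J.X 56.3%, J.G 26.3% and Z 6.78%. I book no capture after the second portion, so later J.X stays at 56.3% in my ledger.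

The forecast says J has run out first, with J.X 51%, J.G 27.5%, Z 8.5% and later J.X 51%, since “nothing further can form J.X”. It captures about 78% in a ratio of 1.85, where I have 82.5% and 2.14.

The simulation of this flask gives J has run out first, with J.X 52.3%, J.G 27.3%, Z 7.91% and later J.X 52.3%. Its unbound pool is 20.4% against my 17.5%, its J.X over J.G reads 1.92, and at 0.663 d J used X at 0.59 of the forward rate of X into Z. For the flask with 0.880 equiv of J, the leak number 0.741 gives b of 0.220, a pool of 0.797 after the first portion and a capture of 40.1%; that flask holds J.X 26.6% and J.G 13.1%, together 39.7%.

The numbers belong to no real substance.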